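**Retrosynthetic overview**
- The target comes from one acidolysis that removes three 4-methoxybenzyl (PMB) groups from a fully protected (R)-ester. No ring is formed anywhere; both benzene rings are bought.
- Key disconnection: the C2–O(acyl) bond. Ferulic acid O–H adds to a carbene from an α-diazo ester in an enantioselective O–H insertion, which makes the C–O bond and sets C2 as R in the same step.
- The α-diazo ester comes from the protected propanoate by trifluoroacetylation and deacylative diazo transfer.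
- The protected propanoate comes from 3-(3,4-dihydroxyphenyl)propanoic acid by one exhaustive O-alkylation.

Assumption: the target is the (2R, E) isomer, as read from the SMILES. In step 3 the antipode of the chiral acid co-catalyst that gives R is fixed by an initial screen of both commercial antipodes; the (R)-acid is written here.

**Step 1**
Reactants: 1 3-(3,4-dihydroxyphenyl)propanoic acid (dihydrocaffeic acid)
Product: 2 4-methoxybenzyl 3-[3,4-bis(4-methoxybenzyloxy)phenyl]propanoate
Conditions: PMBCl (3.6 equiv), K2CO3 (4.5 equiv), TBAI (10 mol%), DMF, N2, 60 °C, 12 h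
Reagents that add atoms: 4-methoxybenzyl chloride, COc1ccc(CCl)cc1
Why: Exhaustive SN2 O-alkylation (Williamson ether synthesis plus carboxylate alkylation) of the two phenoxides and the carboxylate by an activated benzylic chloride, run under N2 so the catechol is not air-oxidised.

**Step 2**
Reactants: 2 4-methoxybenzyl 3-[3,4-bis(4-methoxybenzyloxy)phenyl]propanoate
Product: 4 4-methoxybenzyl 2-diazo-3-[3,4-bis(4-methoxybenzyloxy)phenyl]propanoate, via α-trifluoroacetyl ester 3 (not isolated)
Conditions: LiHMDS (1.15 equiv), THF, −78 °C; CF3CO2CH2CF3 (1.3 equiv), −78 °C, aq. HCl quench; then p-ABSA (1.5 equiv), Et3N (1.5 equiv), H2O (1 equiv), MeCN, rt, 3 h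
Reagents that add atoms: 2,2,2-trifluoroethyl trifluoroacetate, FC(F)(F)COC(=O)C(F)(F)F (adds the CF3CO group of intermediate 3 only); 4-acetamidobenzenesulfonyl azide, CC(=O)Nc1ccc(cc1)S(=O)(=O)N=[N+]=[N-] (adds the N2 of 4)
Why: Claisen-type trifluoroacetylation of the ester enolate activates C2, and Regitz-type detrifluoroacetylative diazo transfer (Danheiser protocol) then installs N2 while the trifluoroacetyl group leaves on the sulfonamide nitrogen.

**Step 3**
Reactants: 4 4-methoxybenzyl 2-diazo-3-[3,4-bis(4-methoxybenzyloxy)phenyl]propanoate; 5 (E)-ferulic acid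
Product: 7 4-methoxybenzyl (2R)-3-[3,4-bis(4-methoxybenzyloxy)phenyl]-2-{[(2E)-3-(4-hydroxy-3-methoxyphenyl)prop-2-enoyl]oxy}propanoate, via free enol 6 (not isolated)
Conditions: 5 (1.5 equiv), Rh2(TPA)4 (1 mol%), (R)-STRIP [(R)-6,6'-bis(2,4,6-triisopropylphenyl)-SPINOL hydrogen phosphate] (5 mol%), 4 Å MS, CH2Cl2/EtOAc 3:1, −30 °C, 4 added over 2 h by syringe pump; NaHCO3 wash removes excess 5
Reagents that add atoms: none
Why: Proposed new method: an enantioselective carbene O–H insertion of a phenolic cinnamic acid into an α-benzyl α-diazo ester under Rh(II)/chiral phosphoric acid relay catalysis, in which Rh2(TPA)4 extrudes N2 and its bulky triphenylacetate pocket at low temperature holds back the competing 1,2-hydride shift, the carboxylic acid O–H (far more acidic and, once hydrogen-bonded to the phosphate, more reactive than the hindered guaiacol O–H) adds to the carbenoid and releases the free enol 6, and the spiro phosphoric acid then acts as a bifunctional proton shuttle that protonates one face of C2 and so sets the R centre; the closest known reactions are the Rh(II)/chiral phosphoric acid (or chiral guanidine) co-catalysed asymmetric carboxylic acid O–H insertions of α-aryl α-diazo esters and α-diazo ketones, and the racemic Rh2(OAc)4 carboxylic acid insertions of α-alkyl α-diazo esters, whereas an enantioselective version on an α-alkyl diazo ester bearing β-hydrogens, with a free phenol on the acid, is to my knowledge not yet shown.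

**Step 4**
Reactants: 7 4-methoxybenzyl (2R)-3-[3,4-bis(4-methoxybenzyloxy)phenyl]-2-{[(2E)-3-(4-hydroxy-3-methoxyphenyl)prop-2-enoyl]oxy}propanoate
Product: 8 (2R)-3-(3,4-dihydroxyphenyl)-2-{[(2E)-3-(4-hydroxy-3-methoxyphenyl)prop-2-enoyl]oxy}propanoic acid (target)
Conditions: TFA/CH2Cl2 1:4, pentamethylbenzene (10 equiv), 0 °C to rt, 2 h; trituration with hexane/Et2O, then reverse-phase chromatography
Reagents that add atoms: none
Why: Acidolytic (SN1) cleavage of the PMB ester and both aryl PMB ethers, with the 4-methoxybenzyl cations removed by Friedel–Crafts capture on pentamethylbenzene; the non-benzylic α-acyloxy C–O bond, the cinnamate alkene and the aryl methyl ether are inert to TFA and the C2 centre cannot epimerise in acid.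

**Compound list**
1 | 3-(3,4-dihydroxyphenyl)propanoic acid | OC(=O)CCc1ccc(O)c(O)c1 | starting material
2 | 4-methoxybenzyl 3-[3,4-bis(4-methoxybenzyloxy)phenyl]propanoate | COc1ccc(COC(=O)CCc2ccc(OCc3ccc(OC)cc3)c(OCc3ccc(OC)cc3)c2)cc1 | intermediate
3 | 4-methoxybenzyl 2-[3,4-bis(4-methoxybenzyloxy)benzyl]-4,4,4-trifluoro-3-oxobutanoate (racemic; not isolated) | COc1ccc(COC(=O)C(Cc2ccc(OCc3ccc(OC)cc3)c(OCc3ccc(OC)cc3)c2)C(=O)C(F)(F)F)cc1 | intermediate
4 | 4-methoxybenzyl 2-diazo-3-[3,4-bis(4-methoxybenzyloxy)phenyl]propanoate | COc1ccc(COC(=O)C(=[N+]=[N-])Cc2ccc(OCc3ccc(OC)cc3)c(OCc3ccc(OC)cc3)c2)cc1 | intermediate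
5 | (E)-ferulic acid, (2E)-3-(4-hydroxy-3-methoxyphenyl)prop-2-enoic acid | COc1cc(/C=C/C(=O)O)ccc1O | starting material
6 | enol (ketene hemiacetal) tautomer of 7, 1-hydroxy-1-(4-methoxybenzyloxy)-3-[3,4-bis(4-methoxybenzyloxy)phenyl]prop-1-en-2-yl (E)-ferulate (enol geometry not defined; not isolated) | COc1ccc(COC(O)=C(Cc2ccc(OCc3ccc(OC)cc3)c(OCc3ccc(OC)cc3)c2)OC(=O)/C=C/c2ccc(O)c(OC)c2)cc1 | intermediate
7 | 4-methoxybenzyl (2R)-3-[3,4-bis(4-methoxybenzyloxy)phenyl]-2-{[(2E)-3-(4-hydroxy-3-methoxyphenyl)prop-2-enoyl]oxy}propanoate | COc1cc(/C=C/C(=O)O[C@H](Cc2ccc(OCc3ccc(OC)cc3)c(OCc3ccc(OC)cc3)c2)C(=O)OCc2ccc(OC)cc2)ccc1O | intermediate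
8 | (2R)-3-(3,4-dihydroxyphenyl)-2-{[(2E)-3-(4-hydroxy-3-methoxyphenyl)prop-2-enoyl]oxy}propanoic acid | COc1cc(/C=C/C(=O)O[C@H](Cc2ccc(O)c(O)c2)C(=O)O)ccc1O | target

**Step count**
Total steps: 4. Longest linear sequence: 4 (1 → 2 → 4 → 7 → 8); ferulic acid 5 is used as bought.

**Three steps most likely to fail**

Step 3 (the proposed new insertion). The risks are 1,2-hydride shift of the carbenoid to the protected caffeate, insertion into the phenol O–H of 5, and low enantioselectivity in the proton transfer. The fallback uses known chemistry; it sets out from 4 and comes back at 7. Oxidation of the diazo group of 4 with dimethyldioxirane (acetone, 0 °C) gives 4-methoxybenzyl 3-[3,4-bis(4-methoxybenzyloxy)phenyl]-2-oxopropanoate F1. Asymmetric hydrogenation with a Ru(II)–diphosphine catalyst of the SEGPHOS/SunPhos class (or a ketoreductase), antipode chosen for S, gives 4-methoxybenzyl (2S)-3-[3,4-bis(4-methoxybenzyloxy)phenyl]-2-hydroxypropanoate F2. Mitsunobu esterification of F2 with 5 (PPh3, DIAD, THF, 0 °C) forms the same C–O bond with clean inversion and gives 7 as the R ester; the free phenol of 5 is tolerated because the carboxylic acid is the far better Mitsunobu pronucleophile. Material from this path also serves as a reference for the absolute configuration of 7.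

Step 2 (diazo ester formation). The risks are incomplete trifluoroacetylation of a simple ester enolate and loss of 4 on silica. The fallback sets out from 2 and comes back at 4. Electrophilic azidation of the potassium enolate of 2 (KHMDS, THF, −78 °C; 2,4,6-triisopropylbenzenesulfonyl azide; AcOH quench) gives racemic 4-methoxybenzyl 2-azido-3-[3,4-bis(4-methoxybenzyloxy)phenyl]propanoate F3. Staudinger reduction (PPh3, THF/H2O) gives racemic 4-methoxybenzyl 2-amino-3-[3,4-bis(4-methoxybenzyloxy)phenyl]propanoate F4. Diazotisation of F4 with isoamyl nitrite and catalytic AcOH in refluxing CHCl3 gives 4.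

Step 4 (global deprotection). The risk is C-benzylation of the electron-rich catechol and guaiacol rings by PMB cations despite the scavenger. The fallback changes the protecting groups from benzyl-type to acetal-type, so that no stabilised benzyl cation is ever formed; it sets out from 1 and comes back at 8. Treatment of 1 with MOMCl (3.6 equiv) and i-Pr2NEt in CH2Cl2 gives methoxymethyl 3-[3,4-bis(methoxymethoxy)phenyl]propanoate F5. The conditions of step 2 convert F5, through methoxymethyl 2-[3,4-bis(methoxymethoxy)benzyl]-4,4,4-trifluoro-3-oxobutanoate F6 (not isolated), into methoxymethyl 2-diazo-3-[3,4-bis(methoxymethoxy)phenyl]propanoate F7. The conditions of step 3 with 5 convert F7, through the corresponding free enol 1-hydroxy-1-(methoxymethoxy)-3-[3,4-bis(methoxymethoxy)phenyl]prop-1-en-2-yl (E)-ferulate F8 (not isolated), into methoxymethyl (2R)-3-[3,4-bis(methoxymethoxy)phenyl]-2-{[(2E)-3-(4-hydroxy-3-methoxyphenyl)prop-2-enoyl]oxy}propanoate F9. Hydrolysis of the three acetals of F9 (2 M aq. HCl/THF 1:3, 40 °C) gives 8.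

**Further compounds**
F1 | step 3 | 4-methoxybenzyl 3-[3,4-bis(4-methoxybenzyloxy)phenyl]-2-oxopropanoate | COc1ccc(COC(=O)C(=O)Cc2ccc(OCc3ccc(OC)cc3)c(OCc3ccc(OC)cc3)c2)cc1
F2 | step 3 | 4-methoxybenzyl (2S)-3-[3,4-bis(4-methoxybenzyloxy)phenyl]-2-hydroxypropanoate | O[C@@H](Cc1ccc(OCc2ccc(OC)cc2)c(OCc2ccc(OC)cc2)c1)C(=O)OCc1ccc(OC)cc1
F3 | step 2 | 4-methoxybenzyl 2-azido-3-[3,4-bis(4-methoxybenzyloxy)phenyl]propanoate (racemic) | COc1ccc(COC(=O)C(N=[N+]=[N-])Cc2ccc(OCc3ccc(OC)cc3)c(OCc3ccc(OC)cc3)c2)cc1
F4 | step 2 | 4-methoxybenzyl 2-amino-3-[3,4-bis(4-methoxybenzyloxy)phenyl]propanoate (racemic) | COc1ccc(COC(=O)C(N)Cc2ccc(OCc3ccc(OC)cc3)c(OCc3ccc(OC)cc3)c2)cc1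
F5 | step 4 | methoxymethyl 3-[3,4-bis(methoxymethoxy)phenyl]propanoate | COCOC(=O)CCc1ccc(OCOC)c(OCOC)c1
F6 | step 4 | methoxymethyl 2-[3,4-bis(methoxymethoxy)benzyl]-4,4,4-trifluoro-3-oxobutanoate (racemic; not isolated) | COCOC(=O)C(Cc1ccc(OCOC)c(OCOC)c1)C(=O)C(F)(F)F
F7 | step 4 | methoxymethyl 2-diazo-3-[3,4-bis(methoxymethoxy)phenyl]propanoate | COCOC(=O)C(=[N+]=[N-])Cc1ccc(OCOC)c(OCOC)c1
F8 | step 4 | 1-hydroxy-1-(methoxymethoxy)-3-[3,4-bis(methoxymethoxy)phenyl]prop-1-en-2-yl (E)-ferulate (enol; not isolated) | COCOC(O)=C(Cc1ccc(OCOC)c(OCOC)c1)OC(=O)/C=C/c1ccc(O)c(OC)c1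
F9 | step 4 | methoxymethyl (2R)-3-[3,4-bis(methoxymethoxy)phenyl]-2-{[(2E)-3-(4-hydroxy-3-methoxyphenyl)prop-2-enoyl]oxy}propanoate | COCOC(=O)[C@@H](Cc1ccc(OCOC)c(OCOC)c1)OC(=O)/C=C/c1ccc(O)c(OC)c1
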